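Slowness sits at the far end of these flasks: the loss of intermediate to side product B, at 0.0017 s⁻¹, runs slower than its step to target, at 0.049 s⁻¹.

    substrate + reagent ⇌ intermediate (K1 = 35 M⁻¹, k1 = 2.2 M⁻¹ s⁻¹, Ea1 = 42.0 kJ mol⁻¹, ΔH1 = −14.0 kJ mol⁻¹)
    intermediate ⇌ target + by-product (K2 = 0.042 M, k2 = 0.049 s⁻¹, Ea2 = 70.0 kJ mol⁻¹, ΔH2 = −43.0 kJ mol⁻¹)
    substrate + intermediate → side product A (k3 = 0.33 M⁻¹ s⁻¹, Ea3 = 44.0 kJ mol⁻¹)
    intermediate → side product B (k4 = 0.0017 s⁻¹, Ea4 = 79.0 kJ mol⁻¹)
    (constants at 25 °C)

common to all: substrate 0.049 M; reagent 1.50 equiv; time 12 min
- south: temperature 25 °C
- north-west: temperature 40 °C
- north: temperature 10 °C

- percent here means substrate units held: one side product A counts as two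
- all constants are for 25 °C and move with temperature by the activation energies and enthalpies

1. which flask leads in amount of target, in percent of the substrate charged ("all alike" within 1.5 percentage points) (south / north-west / north / all alike)
2. how much target is there at the end, in percent of the substrate charged: south
3. how much target is there at the end, in percent of the substrate charged: north-west
4. how much target is there at the end, in percent of the substrate charged: north

The second step turns over in about 20.4 s, far shorter than the 12 min of the run, so we treat it as a pre-equilibrium. Let x be target as a fraction of the charge. By-product forms with it and stands at the same fraction, so the balance puts intermediate at x times x, times the charged 0.049 M, over the second equilibrium constant. But then the leak to side product B goes with x times x, and the reciprocal of x climbs in a straight line. Its slope is the drain constant, the leak's rate constant times the charged concentration over the second equilibrium constant: 0.119 min⁻¹ in south.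

Temperature is easiest in logarithms. The drain constant carries the energy 122 kJ mol⁻¹, the leak's activation energy minus the second step's enthalpy. The second equilibrium constant moves by 2.51 from south to north on its 43 kJ mol⁻¹, so scaling that logarithm by the energies makes the drain 13.6 times slower in north, 1.13 powers of ten. The first equilibrium constant, scaled likewise, makes it 10.6 times faster in north-west, 1.03 powers.

For a start, the product of the two equilibrium constants, 1.47, with the reagent excess suggests roughly 66.7% of target in south, and we use that start in north and north-west too, crudely. Adding the drain over 12 min to its reciprocal, we reckon 34.2% in south, 6.03% in north-west and 62.3% in north, so north leads.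

The forecast, lower than our reckoning in south and north and higher in north-west, names north with 27% in south, 8% in north-west and 50% in north, holding that “the target peaks early and then drains back through the intermediate into the side products”.

The flask gives north as the leader, with 26.2% in south, 8.14% in north-west and 51.3% in north.

The main reason for the low target in north-west is the return of target and by-product to intermediate: with that return struck out, north-west holds 86.0% of target against 8.14%. The drain constant is built on that return, so from the reading at 12 min it carries south on to 6.00% at 120 min, where the flask stands at 6.89%. Raised by its power of ten, the same constant carries north-west on to 0.675% at 120 min, where the flask stands at 0.820%.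

The numbers of this flask are those of an exercise; the flask was simulated.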